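**Retrosynthetic overview** (labdane numbering: decalin C1–C10, side chain C11–C16, C17 on C8, C18/C19 on C4, C20 on C10)
1. Endgame: C2 senecioate by esterification; the C2 oxygen and the C4 gem-dimethyl group both come from a C4 ketone (MeLi, oxidative 1,3-transposition, Me2CuLi, thermodynamic reduction).
2. Key disconnection, ring B: C5–C6 and C7=C8 are made together by stitching a two-carbon vinylphosphonium unit (C6–C7) between C5 and C8 (Michael addition/intramolecular Wittig). The enabling feature is that the ring B alkene C7=C8 carries a methyl on C8 (so C8 can be a methyl ketone) and lies 1,4 to the ring-fusion carbon C5, which sits next to C4 of ring A; a temporary C4 ketone plus a C5 ester make C5 a soft carbon nucleophile.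
3. C9–C10 (tertiary/quaternary pair): Claisen rearrangement of a Z-allyl vinyl ether, relaying the C4 carbinol chirality of ring A to C10 and the enol ether geometry to C9, and releasing the C8 ketone.
4. Building blocks: ring A (C1–C5, C10, C20) from 3-methylcyclohex-2-en-1-one; C9 and C11–C16 with the C13 carbinol from (S)-linalool (chiral pool); C8/C17 from an ethyl ylide; C6/C7 from vinyltriphenylphosphonium bromide; C18/C19 from methyl nucleophiles.
5. Ring order: ring A is bought, ring B is closed in the key step.

Key step: step 10

Assumption: (S)-(+)-linalool of high enantiomeric purity is taken as a purchasable starting material; locants in the text are those of the labdane skeleton of the target.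

**Route**

Step 1
Reactants: 1 (S)-linalool
Product: 2 (S)-linalool triethylsilyl ether
Conditions: Et3SiOTf, 2,6-lutidine, CH2Cl2, −78 → 0 °C
Reagents that add atoms: triethylsilyl trifluoromethanesulfonate, CC[Si](CC)(CC)OS(=O)(=O)C(F)(F)F
Why: Silylation with the silyl triflate and a hindered pyridine base masks the tertiary allylic alcohol (C13 comes from the chiral pool, no new stereocenter) so that it survives the oxidative transposition of step 14 and the organometallic steps.

Step 2
Reactants: 2 (S)-linalool triethylsilyl ether
Product: 3 (4S)-4-methyl-4-(triethylsilyloxy)hex-5-enal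
Conditions: O3 (1.0 equiv), CH2Cl2/MeOH, pyridine, −78 °C; then Me2S, rt
Reagents that add atoms: ozone, [O-][O+]=O
Why: Ozonolysis with reductive work-up should cleave the electron-rich trisubstituted alkene in preference to the vinyl group beside the quaternary silyloxy carbon when ozone is dosed to one equivalent, giving the C9 aldehyde (no new stereocenter).

Step 3
Reactants: 3 (4S)-4-methyl-4-(triethylsilyloxy)hex-5-enal
Product: 4 (3S,6Z)-7-iodo-3-methyl-3-(triethylsilyloxy)octa-1,6-diene
Conditions: EtPPh3I, n-BuLi, THF, 0 °C; I2, −78 °C; NaN(SiMe3)2, −78 → −20 °C; then 3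
Reagents that add atoms: ethyltriphenylphosphonium iodide, CC[P+](c1ccccc1)(c1ccccc1)c1ccccc1.[I-]; iodine, [I][I]
Why: Stork–Zhao-type Wittig olefination with the α-iodo ylide made in the flask should give the Z-2-iodo-2-alkene (iodine cis to the chain), which fixes the enol ether geometry used in step 7.

Step 4
Reactants: 5 3-methylcyclohex-2-en-1-one
Product: 6 2-iodo-3-methylcyclohex-2-en-1-one
Conditions: I2, K2CO3, DMAP (cat.), THF/H2O, rt
Reagents that add atoms: iodine, [I][I]
Why: α-Iodination of the enone (conjugate addition of the nucleophilic catalyst, iodination of the enolate, elimination; Morita–Baylis–Hillman-type pathway) puts a handle on C5 (no stereocenter).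

Step 5
Reactants: 6 2-iodo-3-methylcyclohex-2-en-1-one
Product: 7 (1S)-2-iodo-3-methylcyclohex-2-en-1-ol
Conditions: (R)-2-methyl-CBS-oxazaborolidine (10 mol %), BH3·SMe2, THF, −20 °C; aqueous NH4Cl
Reagents that add atoms: none
Why: Corey–Bakshi–Shibata reduction, with the iodovinyl group acting as the large ketone substituent, should give the S carbinol at C4 under catalyst control (the catalyst enantiomer is chosen for this sense); this center later relays its chirality to C10.

Step 6
Reactants: 7 (1S)-2-iodo-3-methylcyclohex-2-en-1-ol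
Product: 8 methyl (6S)-6-hydroxy-2-methylcyclohex-1-ene-1-carboxylate
Conditions: Pd(OAc)2 (5 mol %), PPh3, CO (1 atm), MeOH, Et3N, DMF, 60 °C
Reagents that add atoms: carbon monoxide, [C-]#[O+]; methanol, CO
Why: Palladium-catalysed methoxycarbonylation of the vinyl iodide (oxidative addition, CO insertion, methanolysis) installs the C5 ester that later marks and acidifies C5, leaving the carbinol center untouched.

Step 7
Reactants: 8 methyl (6S)-6-hydroxy-2-methylcyclohex-1-ene-1-carboxylate; 4 (3S,6Z)-7-iodo-3-methyl-3-(triethylsilyloxy)octa-1,6-diene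
Product: 10 methyl (6S)-6-methyl-6-[(3S,6S)-6-methyl-2-oxo-6-(triethylsilyloxy)oct-7-en-3-yl]cyclohex-1-ene-1-carboxylate, via Z-allyl vinyl ether 9 (not isolated)
Conditions: CuI (10 mol %), 3,4,7,8-tetramethyl-1,10-phenanthroline (20 mol %), Cs2CO3, toluene, 80 °C; filtration; then o-xylene, 140 °C
Reagents that add atoms: none
Why: Ullmann-type copper-catalysed C–O coupling with retention of alkene geometry gives the Z-allyl vinyl ether, whose Claisen rearrangement forms C9–C10 suprafacially on the ring face that carried the C4–O bond (sets quaternary C10) through a chair transition state that keeps the chain of the Z-enol ether away from ring A (sets C9), and releases the C8 methyl ketone.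

Step 8
Reactants: 10 methyl (6S)-6-methyl-6-[(3S,6S)-6-methyl-2-oxo-6-(triethylsilyloxy)oct-7-en-3-yl]cyclohex-1-ene-1-carboxylate
Product: 12 methyl 6-hydroxy-2-methyl-2-[(3S,6S)-6-methyl-2-oxo-6-(triethylsilyloxy)oct-7-en-3-yl]cyclohexane-1-carboxylate (quaternary carbon as in 10; epimers at C1 and C6 of the ring), via pinacol boronate 11 (not isolated)
Conditions: CuCl (5 mol %), DPEphos, NaOt-Bu (cat.), B2pin2, MeOH, THF, rt; then NaBO3·4H2O, THF/H2O, rt
Reagents that add atoms: sodium perborate, [Na+].[O-]OB=O
Why: Copper-catalysed conjugate borylation of the α,β-unsaturated ester at C4 followed by oxidation of the C–B bond returns oxygen to C4; the new centers at C4 and C5 need no control because both are erased in steps 9 to 11.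

Step 9
Reactants: 12 methyl 6-hydroxy-2-methyl-2-[(3S,6S)-6-methyl-2-oxo-6-(triethylsilyloxy)oct-7-en-3-yl]cyclohexane-1-carboxylate
Product: 13 methyl 2-methyl-6-oxo-2-[(3S,6S)-6-methyl-2-oxo-6-(triethylsilyloxy)oct-7-en-3-yl]cyclohexane-1-carboxylate
Conditions: Dess–Martin periodinane, pyridine, CH2Cl2, rt
Reagents that add atoms: none
Why: Dess–Martin oxidation of the secondary alcohol gives the β-keto ester and so makes C5–H the most acidic position of the molecule (no lasting stereocenter).

Step 10
Reactants: 13 methyl 2-methyl-6-oxo-2-[(3S,6S)-6-methyl-2-oxo-6-(triethylsilyloxy)oct-7-en-3-yl]cyclohexane-1-carboxylate; 14 vinyltriphenylphosphonium bromide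
Product: 16 bicyclic β-keto ester (decalin of the target with C4=O and CO2Me on C5; C7=C8 in place; 13-OSiEt3; C5 epimers), via phosphorus ylide 15 (not isolated)
Conditions: NaH (1.0 equiv), THF/DMF, 0 °C; then 14, rt → 65 °C
Reagents that add atoms: none
Why: NaH removes the C5 proton of the β-keto ester (the only C–H acidic enough for one equivalent of base), the enolate adds through carbon to the vinylphosphonium salt (C5–C6) to give ylide 15, and the ylide olefinates the C8 methyl ketone held 1,4 to C5 (C7=C8, Ph3P=O lost). The closest known reaction type is the Schweizer annulation, in which β-dicarbonyl carbon acids bearing a ketone are converted by vinyltriphenylphosphonium bromide into cyclopentenes and cyclohexenes by Michael addition and intramolecular Wittig reaction. Ring B is closed by 6-exo-trig attack of the ylide carbon C7 on the C8 carbonyl (oxaphosphetane, then cycloreversion), so the new double bond is endocyclic and cis. The only new stereocenter, quaternary C5, need not be controlled because its ester is removed in step 11 and C5 is then set by protonation; C9, C10 and C13 are not affected. The step needs C- rather than O-alkylation (the O-adduct can revert while the C-adduct is drained by the irreversible olefination) and olefination of C8 rather than of the C4 ketone or the ester (only C8 is reached through a six-membered ring, the others would give cyclobutenes).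

Step 11
Reactants: 16 bicyclic β-keto ester
Product: 17 trans-fused ketone (C4=O; H on C5 anti to the C10 methyl; C7=C8; 13-OSiEt3)
Conditions: LiCl, H2O, DMSO, 140 °C
Reagents that add atoms: none
Why: Krapcho dealkoxycarbonylation (chloride attack on the methyl ester, loss of CO2) gives the C4 enol, which should be protonated at C5 on the face opposite to the angular C10 methyl, and equilibration α to the ketone should also favour the trans ring fusion (sets C5).

Step 12
Reactants: 17 trans-fused ketone
Product: 19 enone (C4=O; C2=C3), via trimethylsilyl enol ether 18 (not isolated)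
Conditions: LiN(i-Pr)2, THF, −78 °C; Me3SiCl; then Pd(OAc)2, MeCN, rt
Reagents that add atoms: none
Why: Saegusa–Ito oxidation: kinetic deprotonation should occur at the C3 methylene rather than at the hindered ring-fusion methine C5, and the silyl enol ether is dehydrogenated by Pd(OAc)2 to the C2=C3 enone (no new stereocenter).

Step 13
Reactants: 19 enone
Product: 20 tertiary allylic alcohol (C4 bears OH and CH3; C2=C3; C4 epimers)
Conditions: MeLi, Et2O, −78 °C
Reagents that add atoms: methyllithium, [Li]C
Why: 1,2-Addition of methyllithium to the enone carbonyl brings in the first C4 methyl group; the configuration of the new carbinol is irrelevant because C4 becomes planar again in step 14.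

Step 14
Reactants: 20 tertiary allylic alcohol
Product: 21 transposed enone (C2=O; C3=C4 with CH3 on C4)
Conditions: pyridinium chlorochromate (C5H5NH[CrO3Cl]), Celite, CH2Cl2, rt
Reagents that add atoms: none
Why: Babler–Dauben oxidative transposition: the tertiary allylic chromate ester undergoes a [3,3] shift to C2 and is oxidised, moving the oxygen from C4 to C2, while the silylated tertiary allylic alcohol at C13 cannot react.

Step 15
Reactants: 21 transposed enone
Product: 22 ketone (C2=O; gem-dimethyl C4)
Conditions: Me2CuLi (from MeLi and CuI), Et2O, −20 → 0 °C; aqueous NH4Cl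
Reagents that add atoms: lithium dimethylcuprate, [Li+].C[Cu-]C
Why: Conjugate addition of the Gilman cuprate to the β-methyl enone creates the gem-dimethyl carbon C4 (not a stereocenter) and leaves the C2 ketone.

Step 16
Reactants: 22 ketone
Product: 23 alcohol (2-OH equatorial as in the target; 13-OSiEt3)
Conditions: Li, NH3 (l), THF, t-BuOH, −78 → −33 °C; NH4Cl
Reagents that add atoms: none
Why: Dissolving-metal reduction of the ketone should proceed under thermodynamic control to the equatorial C2 alcohol, trans to the axial methyl groups on C4 and C10 (sets C2), whereas hydride reagents would attack from the equatorial side and give the axial epimer; isolated alkenes and the silyl ether are inert.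

Step 17
Reactants: 23 alcohol; 24 3-methylbut-2-enoic acid
Product: 25 13-O-triethylsilyl ether of the target
Conditions: N,N'-dicyclohexylcarbodiimide, DMAP (cat.), CH2Cl2, 0 °C → rt
Reagents that add atoms: none
Why: Steglich esterification acylates the unhindered equatorial secondary alcohol with the α,β-unsaturated acid without touching the configuration at C2.

Step 18
Reactants: 25 13-O-triethylsilyl ether of the target
Product: 26 CNP0252389.1
Conditions: HF·pyridine, pyridine, THF, 0 °C → rt
Reagents that add atoms: none
Why: Fluoride-mediated cleavage of the tertiary triethylsilyl ether under buffered conditions frees the C13 alcohol without ionising the tertiary allylic position or cleaving the senecioate.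

**Compound list**
1 | (S)-linalool, (3S)-3,7-dimethylocta-1,6-dien-3-ol | C=C[C@@](C)(O)CCC=C(C)C | starting material
2 | (S)-linalool triethylsilyl ether | C=C[C@@](C)(O[Si](CC)(CC)CC)CCC=C(C)C | intermediate
3 | (4S)-4-methyl-4-(triethylsilyloxy)hex-5-enal | C=C[C@@](C)(O[Si](CC)(CC)CC)CCC=O | intermediate
4 | (3S,6Z)-7-iodo-3-methyl-3-(triethylsilyloxy)octa-1,6-diene | C=C[C@@](C)(O[Si](CC)(CC)CC)CC/C=C(/C)I | intermediate
5 | 3-methylcyclohex-2-en-1-one | CC1=CC(=O)CCC1 | starting material
6 | 2-iodo-3-methylcyclohex-2-en-1-one | CC1=C(I)C(=O)CCC1 | intermediate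
7 | (1S)-2-iodo-3-methylcyclohex-2-en-1-ol | O[C@H]1CCCC(C)=C1I | intermediate
8 | methyl (6S)-6-hydroxy-2-methylcyclohex-1-ene-1-carboxylate | O[C@H]1CCCC(C)=C1C(=O)OC | intermediate
9 | Z-allyl vinyl ether: methyl (6S)-2-methyl-6-{[(2Z,6S)-6-methyl-6-(triethylsilyloxy)octa-2,7-dien-2-yl]oxy}cyclohex-1-ene-1-carboxylate | C=C[C@@](C)(O[Si](CC)(CC)CC)CC/C=C(/C)O[C@H]1CCCC(C)=C1C(=O)OC | intermediate
10 | methyl (6S)-6-methyl-6-[(3S,6S)-6-methyl-2-oxo-6-(triethylsilyloxy)oct-7-en-3-yl]cyclohex-1-ene-1-carboxylate | C=C[C@@](C)(O[Si](CC)(CC)CC)CC[C@H](C(C)=O)[C@]1(C)CCCC=C1C(=O)OC | intermediate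
11 | pinacol boronate: as 12 with B(pin) in place of OH (epimers at the two new ring centers) | C=C[C@@](C)(O[Si](CC)(CC)CC)CC[C@H](C(C)=O)[C@]1(C)CCCC(B2OC(C)(C)C(C)(C)O2)C1C(=O)OC | intermediate
12 | methyl 6-hydroxy-2-methyl-2-[(3S,6S)-6-methyl-2-oxo-6-(triethylsilyloxy)oct-7-en-3-yl]cyclohexane-1-carboxylate (quaternary carbon as in 10; epimers at C1 and C6) | C=C[C@@](C)(O[Si](CC)(CC)CC)CC[C@H](C(C)=O)[C@]1(C)CCCC(O)C1C(=O)OC | intermediate
13 | methyl 2-methyl-6-oxo-2-[(3S,6S)-6-methyl-2-oxo-6-(triethylsilyloxy)oct-7-en-3-yl]cyclohexane-1-carboxylate (quaternary carbon as in 10; keto/enol at C1) | C=C[C@@](C)(O[Si](CC)(CC)CC)CC[C@H](C(C)=O)[C@]1(C)CCCC(=O)C1C(=O)OC | intermediate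
14 | vinyltriphenylphosphonium bromide | C=C[P+](c1ccccc1)(c1ccccc1)c1ccccc1.[Br-] | starting material
15 | phosphorus ylide: 13 carrying CH2–CH=PPh3 on the carbon between ketone and ester | C=C[C@@](C)(O[Si](CC)(CC)CC)CC[C@H](C(C)=O)[C@]1(C)CCCC(=O)C1(CC=P(c2ccccc2)(c2ccccc2)c2ccccc2)C(=O)OC | intermediate
16 | bicyclic β-keto ester: decalin of the target with C4=O, CO2Me on C5, C7=C8, 13-OSiEt3 (C9, C10, C13 as in the target; C5 epimers) | C=C[C@@](C)(O[Si](CC)(CC)CC)CC[C@@H]1C(C)=CCC2(C(=O)OC)C(=O)CCC[C@@]12C | intermediate
17 | trans-fused ketone: C4=O, H on C5 anti to the C10 methyl, C7=C8, 13-OSiEt3 | C=C[C@@](C)(O[Si](CC)(CC)CC)CC[C@@H]1C(C)=CC[C@@H]2C(=O)CCC[C@@]12C | intermediate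
18 | trimethylsilyl enol ether of 17 (C3=C4) | C=C[C@@](C)(O[Si](CC)(CC)CC)CC[C@@H]1C(C)=CC[C@@H]2C(O[Si](C)(C)C)=CCC[C@@]12C | intermediate
19 | enone: C4=O, C2=C3 | C=C[C@@](C)(O[Si](CC)(CC)CC)CC[C@@H]1C(C)=CC[C@@H]2C(=O)C=CC[C@@]12C | intermediate
20 | tertiary allylic alcohol: C4(OH)CH3, C2=C3 (C4 epimers) | C=C[C@@](C)(O[Si](CC)(CC)CC)CC[C@@H]1C(C)=CC[C@@H]2C(C)(O)C=CC[C@@]12C | intermediate
21 | transposed enone: C2=O, C3=C4(CH3) | C=C[C@@](C)(O[Si](CC)(CC)CC)CC[C@@H]1C(C)=CC[C@@H]2C(C)=CC(=O)C[C@@]12C | intermediate
22 | ketone: C2=O, gem-dimethyl C4 | C=C[C@@](C)(O[Si](CC)(CC)CC)CC[C@@H]1C(C)=CC[C@@H]2C(C)(C)CC(=O)C[C@@]12C | intermediate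
23 | alcohol: equatorial 2-OH (configuration of the target), 13-OSiEt3 | C=C[C@@](C)(O[Si](CC)(CC)CC)CC[C@@H]1C(C)=CC[C@@H]2C(C)(C)C[C@@H](O)C[C@@]12C | intermediate
24 | 3-methylbut-2-enoic acid (senecioic acid) | CC(C)=CC(=O)O | starting material
25 | 13-O-triethylsilyl ether of the target | C=C[C@@](C)(O[Si](CC)(CC)CC)CC[C@@H]1C(C)=CC[C@@H]2C(C)(C)C[C@@H](OC(=O)C=C(C)C)C[C@@]12C | intermediate
26 | CNP0252389.1 | C=C[C@@](C)(O)CC[C@@H]1C(C)=CC[C@@H]2C(C)(C)C[C@@H](OC(=O)C=C(C)C)C[C@@]12C | target

**Step count and risks**

Total step count: 18. Longest linear sequence: 15 steps (steps 1–3 and 7–18 from 1; the ring A branch, steps 4–6 and 7–18 from 5, is equally long).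

Steps most likely to fail:

1. Step 10. C–C bond formation at the tertiary enolate carbon next to quaternary C10 may be too slow, so that O-alkylation, polymerisation of the vinylphosphonium salt or protonation of the ylide take over and ring B is not closed. Fallback (allylation, then ring-closing metathesis), setting out from 10: Wittig methylenation of the C8 ketone (Ph3P=CH2, THF) should give isopropenyl enoate F1; conjugate borylation/oxidation and Dess–Martin oxidation as in steps 8 and 9 should give hydroxy ester F2 and β-keto ester F3; C-allylation (allyl bromide, K2CO3, acetone) should give allyl keto ester F4; ring-closing metathesis of F4 with RuCl2(=CHPh)(PCy3)(H2IMes), the second-generation Grubbs catalyst (CH2Cl2, 40 °C), should join C7 to C8 and come back to the route at 16.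

2. Step 7. The copper-mediated C–O bond formation may stall at the hindered secondary allylic alcohol while the vinyl iodide is lost by dehydroiodination, and leakage of the rearrangement through a boat arrangement would erode the C9 configuration. Fallback (enol ether by carbonyl alkylidenation), setting out from 8 and 3: acetylation of 8 (Ac2O, pyridine, DMAP) should give allylic acetate F5, and (PhO)3P/Br2 should convert 3 into 1,1-dibromide F6; Takai–Utimoto alkylidenation of the acetate carbonyl of F5 with F6 (TiCl4, Zn, TMEDA, THF), a reaction that gives Z-alkenyl ethers, should give the same allyl vinyl ether 9, and heating as in step 7 comes back to the route at 10.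

3. Step 11. Protonation of the enol released on decarboxylation from the face of the C10 methyl, or equilibration of the ketone toward the cis ring fusion. Fallback (kinetic protonation of a defined enolate), setting out from 16: if decarboxylation gives mainly cis-fused ketone F7, it is carried through step 12 to cis-enone F8; LiN(i-Pr)2 (THF, −78 °C) removes the only α′ hydrogen of F8 (C5–H) to give lithium dienolate F9, and protonation of F9 at −78 °C with 2,6-di-tert-butyl-4-methylphenol on the face opposite to the C10 methyl comes back to the route at 19.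

Further compounds
F1 | step 10 | isopropenyl enoate: 10 with C8=CH2 in place of C8=O | C=C[C@@](C)(O[Si](CC)(CC)CC)CC[C@H](C(C)=C)[C@]1(C)CCCC=C1C(=O)OC
F2 | step 10 | hydroxy ester: 12 with C8=CH2 in place of C8=O | C=C[C@@](C)(O[Si](CC)(CC)CC)CC[C@H](C(C)=C)[C@]1(C)CCCC(O)C1C(=O)OC
F3 | step 10 | β-keto ester: 13 with C8=CH2 in place of C8=O | C=C[C@@](C)(O[Si](CC)(CC)CC)CC[C@H](C(C)=C)[C@]1(C)CCCC(=O)C1C(=O)OC
F4 | step 10 | allyl keto ester: F3 allylated on the carbon between ketone and ester | C=C[C@@](C)(O[Si](CC)(CC)CC)CC[C@H](C(C)=C)[C@]1(C)CCCC(=O)C1(CC=C)C(=O)OC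
F5 | step 7 | allylic acetate: methyl (6S)-6-acetoxy-2-methylcyclohex-1-ene-1-carboxylate | CC(=O)O[C@H]1CCCC(C)=C1C(=O)OC
F6 | step 7 | 1,1-dibromide: (3S)-6,6-dibromo-3-methyl-3-(triethylsilyloxy)hex-1-ene | C=C[C@@](C)(O[Si](CC)(CC)CC)CCC(Br)Br
F7 | step 11 | cis-fused ketone: C5 epimer of 17 | C=C[C@@](C)(O[Si](CC)(CC)CC)CC[C@@H]1C(C)=CC[C@H]2C(=O)CCC[C@@]12C
F8 | step 11 | cis-enone: C5 epimer of 19 | C=C[C@@](C)(O[Si](CC)(CC)CC)CC[C@@H]1C(C)=CC[C@H]2C(=O)C=CC[C@@]12C
F9 | step 11 | lithium dienolate of 19 (C4–O−, C4=C5, C2=C3) | C=C[C@@](C)(O[Si](CC)(CC)CC)CC[C@@H]1C(C)=CCC2=C([O-])C=CC[C@@]12C.[Li+]
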